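## The problem

Compound 15 is a benzophenone whose ring A is fully substituted: C1 carries the 3-hydroxybenzoyl group, C2 and C6 carry free phenols, C3 and C5 carry prenyl groups, and C4 carries the only methyl ether. It has no stereocentre and no ring to close, and both alkenes end in two identical methyl groups. The task is therefore one of regiochemistry and chemoselectivity on a phloroglucinol core. Four oxygens must be told apart: O4 is methylated, while O2, O6 and O3' stay free. The two side chains must reach C3 and C5 as normal prenyl groups; a phloroglucinol anion and a prenyl halide typically also give O-prenyl ethers, geminal diprenyl dienones and reverse-prenyl groups. The diaryl ketone sits between two ortho phenols and must survive any organometallic reagent used on the ring. A prenyl group next to a free phenol closes to a 2,2-dimethylchroman under acid, so acylation and any acidic deprotection must be finished before the side chains exist. The enabling feature is that each prenyl CH2 (C1'') is bonded to a ring carbon (C3, C5) ortho to a free phenol (O2, O6). Each benzylic carbon can therefore become the electrophilic end of an o-quinone methide (O2=C2–C3=C1'' and O6=C6–C5=C1''), and the C1''–C2'' bond can be made with an alkenyl nucleophile.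

## Retrosynthesis

**15 from 14 (O3'–Si).** The last cut is the silyl ether on ring B. A silyl group is chosen because fluoride removes it; acid would cyclize the two o-prenylphenol units. The forward step only has to leave the alkenes and the free phenols alone.

**14 from 8 and 9 (both C1''–C2'' bonds).** Cutting each prenyl group between its benzylic CH2 and its alkene carbon reverses the usual polarity: the ring supplies two electrophilic benzylic carbons and the reagent 9 supplies the alkenyl nucleophile. The neighbouring cut, ring carbon to C1'' with a prenyl electrophile, is the one that gives O-, geminal and reverse prenylation. Here each benzylic carbon has one leaving group and can take one nucleophile only. The bis-Mannich base 8 holds both benzylic carbons as amines; it is quaternized in the flask to 10 and reacts through the o-quinone methides 11 and 13 and the half-way compound 12. The forward reaction must add at the methide carbons and spare the ketone.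

**8 from 6 and 7 (both C3–C1'' and C5–C1'' bonds).** The two aminomethyl arms are removed by a retro-Mannich cut. Ring A of 6 has exactly two free carbons, each ortho to a phenol and activated by three oxygens, so the iminium salt 7 has no other site to attack once ring B is masked. The forward reaction must go twice.

**6 from 5 (O3'–Si).** Ring B of 5 carries a free phenol that would itself undergo aminomethylation. Only O3' in 5 is neither hindered nor hydrogen-bonded to the ketone, so one equivalent of silyl chloride should find it.

**5 from 4 (O4–CH3).** The methyl ether is cut next. In 4 the phenol para to the ketone is the most acidic of the four, so one equivalent of base and of methylating agent should select O4. Methylating before silylating matters, because O4 would otherwise compete with O3' for the silyl chloride.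

**4 from 1 and 2 (C1–carbonyl bond).** The diaryl ketone is cut at the ring A side by a Houben–Hoesch disconnection, through the ketiminium salt 3. Compound 1 is symmetric, so no regiochemistry arises, and the iminium stage prevents a second acylation. This is the only strongly acidic step and it comes first.

## Roads not taken

**Alternative 1:** Ring A is cut at C2–C3 and C4–C5 and assembled by a Danheiser benzannulation. Heating the 2-prenyl-3-silyloxycyclobutenone A2 with the methoxyalkyne A3 would give the phenol A1 by four-electron ring opening to a vinylketene, [2+2] addition of the alkyne, a second ring opening and six-electron closure.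
- Merits: the prenyl–methoxy–prenyl order is fixed by the topology of the cascade, both side chains arrive already attached, and no organometallic reagent meets a ketone. In certainty of substitution pattern this road is better than the chosen one.
- Weak points: A1 still lacks the benzoyl group. It would have to be put on the last free ring carbon, between two oxygens, after both prenyl groups exist, and Friedel–Crafts or Fries conditions there invite chroman formation. A2 and A3 are sensitive and each needs several steps.
- Comparison: the chosen plan offers commodity aromatic starting materials, a ketone in place from step 1, and six steps with all acid chemistry before the side chains.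

**Alternative 2:** The C1–carbonyl and C2–O2 bonds are cut together. Fluoride would unmask an aryne from the silyl triflate A5; the carboxylate oxygen of the acid A6 adds at C2 and the resulting C1 aryl anion takes the acyl carbon, giving the bis-MOM ether A4.
- Merits: the hindered ketone and its ortho phenol form convergently in one late step, and the C6 alkoxy group directs the oxygen to the distal aryne carbon. No nucleophile has to discriminate between a ketone and another electrophile. In convergence this road is better than the chosen one.
- Weak points: A5 is a hexasubstituted benzene that already carries both prenyl groups, so the prenylation problem is moved into a long precursor synthesis and not solved. The aryne sits next to a prenyl group with allylic hydrogens, so an ene reaction is open to it. Protonation can stop the sequence at the aryl ester. Removing two MOM groups from A4 needs acid beside o-prenylphenols.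
- Comparison: the chosen plan solves the prenylation directly and deprotects with fluoride.

**Alternative 3:** Ring A is cut at C1–C2 and traced back to the pyrone A8. A magnesium alkoxide would open the lactone, and the carbanion between the two ketones (future C1) would acylate the released ester carbon (future C2) to give the ring-B MOM ether A7.
- Merits: the closure imitates polyketide folding, needs only mild base, and avoids both Friedel–Crafts chemistry and organometallic addition near a ketone.
- Weak points: A8 is a fully substituted pyrone. Its C5 prenyl group cannot be introduced by simple enolate alkylation, its O4 methylation competes with the 2-pyrone oxygen, and the side-chain acylation must be done on a dienolate that also has acidic prenyl CH2 groups. After ring opening an aldol mode of cyclization competes with the Claisen mode. The MOM group again calls for acid at the end.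
- Comparison: the chosen plan is shorter and rests on simpler precursors. Its own risk, the ketone during the Grignard step, is one that Alternative 3 does not have.

Key step: step 5

Remark on the chemistry: the magnesium phenoxides formed in step 5 (11 to 13) are drawn metal-free, as inner salts or phenols, because the counter-ion does not change the connectivity.

## Route

Step 1
Reactants: 1 phloroglucinol; 2 3-hydroxybenzonitrile
Product: 4 (3-hydroxyphenyl)(2,4,6-trihydroxyphenyl)methanone, via ketiminium chloride 3 (not isolated)
Conditions: ZnCl2, HCl (g), Et2O, 0 °C to rt; then H2O, 100 °C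
Reagents that add atoms: water, O
Why: Houben–Hoesch acylation; the nitrilium species attacks the symmetric, very electron-rich ring of 1 at carbon, the ketiminium salt 3 resists a second acylation, and hot water hydrolyses it to the ketone.

Step 2
Reactants: 4 (3-hydroxyphenyl)(2,4,6-trihydroxyphenyl)methanone
Product: 5 (2,6-dihydroxy-4-methoxyphenyl)(3-hydroxyphenyl)methanone
Conditions: Me2SO4 (1.0 equiv), K2CO3 (1.0 equiv), acetone, 0 °C to rt
Reagents that add atoms: dimethyl sulfate, COS(=O)(=O)OC
Why: Williamson-type O-methylation under acidity control; the phenol para to the ketone is the most acidic of the four, so one equivalent of base should form mainly the O4 phenoxide, as in the selective 7-O-alkylation of 5,7,4'-trihydroxyflavonoids.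

Step 3
Reactants: 5 (2,6-dihydroxy-4-methoxyphenyl)(3-hydroxyphenyl)methanone
Product: 6 [3-(tert-butyldimethylsilyloxy)phenyl](2,6-dihydroxy-4-methoxyphenyl)methanone
Conditions: TBSCl (1.05 equiv), imidazole, DMF, 0 °C
Reagents that add atoms: tert-butyldimethylsilyl chloride, CC(C)(C)[Si](C)(C)Cl
Why: Silyl ether formation; O2 and O6 flank the ketone, are hindered and hydrogen-bonded to it, so one equivalent of silyl chloride should take the unhindered O3'.

Step 4
Reactants: 6 [3-(tert-butyldimethylsilyloxy)phenyl](2,6-dihydroxy-4-methoxyphenyl)methanone; 7 N,N-dimethylmethyleneiminium iodide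
Product: 8 {3,5-bis[(dimethylamino)methyl]-2,6-dihydroxy-4-methoxyphenyl}[3-(tert-butyldimethylsilyloxy)phenyl]methanone
Conditions: 7 (2.5 equiv), Et3N, CH2Cl2, 0 °C to rt
Reagents that add atoms: none
Why: Twofold phenol Mannich aminomethylation; C3 and C5 are the only free carbons of ring A, each ortho to a phenol and activated by three oxygens, and the silylated, acyl-deactivated ring B does not react with the iminium salt.

Step 5
Reactants: 8 {3,5-bis[(dimethylamino)methyl]-2,6-dihydroxy-4-methoxyphenyl}[3-(tert-butyldimethylsilyloxy)phenyl]methanone; 9 2-methylprop-1-enylmagnesium bromide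
Product: 14 [3-(tert-butyldimethylsilyloxy)phenyl][2,6-dihydroxy-4-methoxy-3,5-bis(3-methylbut-2-enyl)phenyl]methanone, via bis(trimethylammonium) diiodide 10 (not isolated), via first o-quinone methide 11 (not isolated), via monoprenyl ammonium phenoxide 12 (not isolated), via second o-quinone methide 13 (not isolated)
Conditions: MeI, THF, rt, then evaporation of volatiles; 9 (7 equiv), THF, −78 °C to rt; aq. NH4Cl
Reagents that add atoms: none
Why: Iodomethane quaternizes the two benzylic amines (Menshutkin reaction) to give 10, the neutral hydrogen-bonded phenols being much poorer nucleophiles without added base. The first two equivalents of 9 convert O2 and O6 into magnesium phenoxides; each phenoxide then expels trimethylamine from the neighbouring benzylic carbon to give an o-quinone methide (11, later 13), and 1,4-addition of the alkenyl carbanion at the exocyclic CH2 restores the aromatic ring and forms C1''–C2'' (12, then 14). The closest known reaction type is the generation of o-quinone methides from o-hydroxybenzyl ammonium salts (Mannich base methiodides) under Grignard conditions with conjugate capture by alkenyl Grignard reagents, here run twice on one ring. No ring closes and no stereocentre forms. The selectivity needed is attack at the methide carbons and not at the diaryl ketone: the ketone lies between two magnesium phenoxides, which makes it a chelated, doubly vinylogous carboxylate shielded by two ortho substituents, while each o-quinone methide is a far stronger electrophile and is consumed by the excess of 9 as it forms. Each benzylic carbon has one leaving group and accepts one nucleophile, and the nucleophile bonds through its alkenyl carbon, which excludes O-prenyl, geminal diprenyl and reverse-prenyl products; O4 is methylated, so no para-quinone methide can form. The methyl groups from iodomethane leave with the amine, and the NH4Cl quench is mild enough not to cyclize the new o-prenylphenols.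

Step 6
Reactants: 14 [3-(tert-butyldimethylsilyloxy)phenyl][2,6-dihydroxy-4-methoxy-3,5-bis(3-methylbut-2-enyl)phenyl]methanone
Product: 15 [2,6-dihydroxy-4-methoxy-3,5-bis(3-methylbut-2-enyl)phenyl](3-hydroxyphenyl)methanone
Conditions: Bu4NF, AcOH, THF, 0 °C
Reagents that add atoms: none
Why: Fluoride-induced desilylation of an aryl silyl ether; the acetic acid buffer keeps the medium near neutral, so neither the alkenes nor the o-prenylphenol pairs are touched.

## Compound list

1 | phloroglucinol (benzene-1,3,5-triol) | Oc1cc(O)cc(O)c1 | starting material
2 | 3-hydroxybenzonitrile | N#Cc1cccc(O)c1 | starting material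
3 | (3-hydroxyphenyl)(2,4,6-trihydroxyphenyl)methaniminium chloride | [NH2+]=C(c1cccc(O)c1)c1c(O)cc(O)cc1O.[Cl-] | intermediate
4 | (3-hydroxyphenyl)(2,4,6-trihydroxyphenyl)methanone | O=C(c1cccc(O)c1)c1c(O)cc(O)cc1O | intermediate
5 | (2,6-dihydroxy-4-methoxyphenyl)(3-hydroxyphenyl)methanone | COc1cc(O)c(C(=O)c2cccc(O)c2)c(O)c1 | intermediate
6 | [3-(tert-butyldimethylsilyloxy)phenyl](2,6-dihydroxy-4-methoxyphenyl)methanone | COc1cc(O)c(C(=O)c2cccc(O[Si](C)(C)C(C)(C)C)c2)c(O)c1 | intermediate
7 | N,N-dimethylmethyleneiminium iodide | C=[N+](C)C.[I-] | starting material
8 | {3,5-bis[(dimethylamino)methyl]-2,6-dihydroxy-4-methoxyphenyl}[3-(tert-butyldimethylsilyloxy)phenyl]methanone | CN(C)Cc1c(O)c(C(=O)c2cccc(O[Si](C)(C)C(C)(C)C)c2)c(O)c(CN(C)C)c1OC | intermediate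
9 | 2-methylprop-1-enylmagnesium bromide | CC(C)=C[Mg]Br | starting material
10 | bis(trimethylammonium) diiodide of 8 (both benzylic nitrogens N-methylated) | C[N+](C)(C)Cc1c(O)c(C(=O)c2cccc(O[Si](C)(C)C(C)(C)C)c2)c(O)c(C[N+](C)(C)C)c1OC.[I-].[I-] | intermediate
11 | first o-quinone methide, 2-[3-(tert-butyldimethylsilyloxy)benzoyl]-5-methoxy-4-methylidene-3-oxo-6-[(trimethylammonio)methyl]cyclohexa-1,5-dien-1-olate | C=C1C(=O)C(C(=O)c2cccc(O[Si](C)(C)C(C)(C)C)c2)=C([O-])C(C[N+](C)(C)C)=C1OC | intermediate
12 | monoprenyl ammonium phenoxide, 2-[3-(tert-butyldimethylsilyloxy)benzoyl]-3-hydroxy-5-methoxy-4-(3-methylbut-2-enyl)-6-[(trimethylammonio)methyl]phenolate | COc1c(CC=C(C)C)c(O)c(C(=O)c2cccc(O[Si](C)(C)C(C)(C)C)c2)c([O-])c1C[N+](C)(C)C | intermediate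
13 | second o-quinone methide, 2-[3-(tert-butyldimethylsilyloxy)benzoyl]-3-hydroxy-5-methoxy-6-methylidene-4-(3-methylbut-2-enyl)cyclohexa-2,4-dien-1-one | C=C1C(=O)C(C(=O)c2cccc(O[Si](C)(C)C(C)(C)C)c2)=C(O)C(CC=C(C)C)=C1OC | intermediate
14 | [3-(tert-butyldimethylsilyloxy)phenyl][2,6-dihydroxy-4-methoxy-3,5-bis(3-methylbut-2-enyl)phenyl]methanone | COc1c(CC=C(C)C)c(O)c(C(=O)c2cccc(O[Si](C)(C)C(C)(C)C)c2)c(O)c1CC=C(C)C | intermediate
15 | [2,6-dihydroxy-4-methoxy-3,5-bis(3-methylbut-2-enyl)phenyl](3-hydroxyphenyl)methanone | COc1c(CC=C(C)C)c(O)c(C(=O)c2cccc(O)c2)c(O)c1CC=C(C)C | target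

## Step count and risks

Total step count: 6. Longest linear sequence: 6 steps, from 1 and 2 to 15.

**Step 5 (key step).**
- What may go wrong: loss of trimethylamine from the magnesium phenoxides may be slow, because each phenoxide is conjugated with and chelated to the ketone and so pushes weakly. If warming is then needed, addition of 9 to the ketone or stalling after one side becomes likely. During quaternization, methylation at oxygen through the ammonium phenoxide tautomer of 8 may compete with methylation at nitrogen.
- Fallback, from 6 to 14 without a quinone methide: both phenols are O-allylated (allyl bromide, K2CO3, acetone, reflux) to [2,6-bis(allyloxy)-4-methoxyphenyl][3-(tert-butyldimethylsilyloxy)phenyl]methanone F1. A twofold aromatic Claisen rearrangement (N,N-diethylaniline, 190 °C) moves each allyl group to the only free ortho carbon and gives (3,5-diallyl-2,6-dihydroxy-4-methoxyphenyl)[3-(tert-butyldimethylsilyloxy)phenyl]methanone F2. Olefin cross-metathesis with 2-methylbut-2-ene (second-generation Grubbs catalyst, CH2Cl2, 40 °C) turns both allyl groups into prenyl groups and rejoins the route at 14.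

**Step 4.**
- What may go wrong: aminomethylation may halt after one carbon, because the first Mannich base can sit as an internal ammonium phenoxide that deactivates the ring. The product may also lose amine on handling and condense to diarylmethanes.
- Fallback, from 6 to 14 one benzylic carbon at a time: one equivalent of 7 gives {3-[(dimethylamino)methyl]-2,6-dihydroxy-4-methoxyphenyl}[3-(tert-butyldimethylsilyloxy)phenyl]methanone F3. Iodomethane converts it in the flask into its methiodide F4, which 9 captures as in step 5 to give [3-(tert-butyldimethylsilyloxy)phenyl][2,6-dihydroxy-4-methoxy-3-(3-methylbut-2-enyl)phenyl]methanone F5. The ring now carries an alkyl group in place of the ammonium arm, and a second aminomethylation with 7 gives {3-[(dimethylamino)methyl]-2,6-dihydroxy-4-methoxy-5-(3-methylbut-2-enyl)phenyl}[3-(tert-butyldimethylsilyloxy)phenyl]methanone F6. Its methiodide F7, again not isolated, is captured by 9 to reach 14.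

**Step 2.**
- What may go wrong: methylation may spill over to O3' or go twice, because the acidity gap between O4 and O3' is moderate and the more basic O3' phenoxide is the better nucleophile once it forms.
- Fallback, from 2 to 5 with the methyl groups set by cleavage instead of alkylation: Hoesch condensation of 2 with commercial 1,3,5-trimethoxybenzene (COc1cc(OC)cc(OC)c1; ZnCl2, HCl, Et2O, then hot water) passes through (3-hydroxyphenyl)(2,4,6-trimethoxyphenyl)methaniminium chloride F8 to (3-hydroxyphenyl)(2,4,6-trimethoxyphenyl)methanone F9. AlCl3 in chlorobenzene at 80 °C, chelated to the ketone, cleaves the two ortho methyl ethers and leaves the para one, rejoining the route at 5.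

**Step 1.**
- What may go wrong: the free phenol of 2 may add through oxygen to the activated nitrile and form imidates, and the precipitating ketiminium salt may occlude unreacted material, so conversion may be incomplete.
- Fallback, from 1 to 4 with a carboxylic acid in place of the nitrile: Friedel–Crafts acylation of 1 with 3-hydroxybenzoic acid (O=C(O)c1cccc(O)c1) in BF3·OEt2 at 90 °C gives 4 directly. A xanthone cannot form because the acid has no ortho hydroxyl group.

## Further compounds

F1 | step 5 | [2,6-bis(allyloxy)-4-methoxyphenyl][3-(tert-butyldimethylsilyloxy)phenyl]methanone | COc1cc(OCC=C)c(C(=O)c2cccc(O[Si](C)(C)C(C)(C)C)c2)c(OCC=C)c1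
F2 | step 5 | (3,5-diallyl-2,6-dihydroxy-4-methoxyphenyl)[3-(tert-butyldimethylsilyloxy)phenyl]methanone | COc1c(CC=C)c(O)c(C(=O)c2cccc(O[Si](C)(C)C(C)(C)C)c2)c(O)c1CC=C
F3 | step 4 | {3-[(dimethylamino)methyl]-2,6-dihydroxy-4-methoxyphenyl}[3-(tert-butyldimethylsilyloxy)phenyl]methanone | CN(C)Cc1c(O)c(C(=O)c2cccc(O[Si](C)(C)C(C)(C)C)c2)c(O)cc1OC
F4 | step 4 | methiodide of F3, {3-[3-(tert-butyldimethylsilyloxy)benzoyl]-2,4-dihydroxy-6-methoxyphenyl}methyl-trimethylammonium iodide | C[N+](C)(C)Cc1c(O)c(C(=O)c2cccc(O[Si](C)(C)C(C)(C)C)c2)c(O)cc1OC.[I-]
F5 | step 4 | [3-(tert-butyldimethylsilyloxy)phenyl][2,6-dihydroxy-4-methoxy-3-(3-methylbut-2-enyl)phenyl]methanone | COc1cc(O)c(C(=O)c2cccc(O[Si](C)(C)C(C)(C)C)c2)c(O)c1CC=C(C)C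
F6 | step 4 | {3-[(dimethylamino)methyl]-2,6-dihydroxy-4-methoxy-5-(3-methylbut-2-enyl)phenyl}[3-(tert-butyldimethylsilyloxy)phenyl]methanone | CN(C)Cc1c(O)c(C(=O)c2cccc(O[Si](C)(C)C(C)(C)C)c2)c(O)c(CC=C(C)C)c1OC
F7 | step 4 | methiodide of F6, {3-[3-(tert-butyldimethylsilyloxy)benzoyl]-2,4-dihydroxy-6-methoxy-5-(3-methylbut-2-enyl)phenyl}methyl-trimethylammonium iodide | C[N+](C)(C)Cc1c(O)c(C(=O)c2cccc(O[Si](C)(C)C(C)(C)C)c2)c(O)c(CC=C(C)C)c1OC.[I-]
F8 | step 2 | (3-hydroxyphenyl)(2,4,6-trimethoxyphenyl)methaniminium chloride | [NH2+]=C(c1cccc(O)c1)c1c(OC)cc(OC)cc1OC.[Cl-]
F9 | step 2 | (3-hydroxyphenyl)(2,4,6-trimethoxyphenyl)methanone | COc1cc(OC)c(C(=O)c2cccc(O)c2)c(OC)c1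
F0 | step 1 | none | none
A1 | alternative 1 | 3-methoxy-2,4-bis(3-methylbut-2-enyl)-5-(triisopropylsilyloxy)phenol | COc1c(CC=C(C)C)c(O)cc(O[Si](C(C)C)(C(C)C)C(C)C)c1CC=C(C)C
A2 | alternative 1 | 2-(3-methylbut-2-enyl)-3-(triisopropylsilyloxy)cyclobut-2-en-1-one | CC(C)=CCC1=C(O[Si](C(C)C)(C(C)C)C(C)C)CC1=O
A3 | alternative 1 | 1-methoxy-5-methylhex-4-en-1-yne | COC#CCC=C(C)C
A4 | alternative 2 | [2-hydroxy-4-methoxy-6-(methoxymethoxy)-3,5-bis(3-methylbut-2-enyl)phenyl][3-(methoxymethoxy)phenyl]methanone | COCOc1c(CC=C(C)C)c(OC)c(CC=C(C)C)c(O)c1C(=O)c1cccc(OCOC)c1
A5 | alternative 2 | 5-methoxy-3-(methoxymethoxy)-4,6-bis(3-methylbut-2-enyl)-2-(trimethylsilyl)phenyl trifluoromethanesulfonate | COCOc1c([Si](C)(C)C)c(OS(=O)(=O)C(F)(F)F)c(CC=C(C)C)c(OC)c1CC=C(C)C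
A6 | alternative 2 | 3-(methoxymethoxy)benzoic acid | COCOc1cccc(C(=O)O)c1
A7 | alternative 3 | [2,6-dihydroxy-4-methoxy-3,5-bis(3-methylbut-2-enyl)phenyl][3-(methoxymethoxy)phenyl]methanone | COc1c(CC=C(C)C)c(O)c(C(=O)c2cccc(OCOC)c2)c(O)c1CC=C(C)C
A8 | alternative 3 | 4-methoxy-6-{2-[3-(methoxymethoxy)phenyl]-2-oxoethyl}-3,5-bis(3-methylbut-2-enyl)-2H-pyran-2-one | COC1=C(CC=C(C)C)C(=O)OC(CC(=O)c2cccc(OCOC)c2)=C1CC=C(C)C
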